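**Plan**
1. Reading of the target: the dihydrobenzofuran is (2S,3S), i.e. 2,3-cis, and the furo[3,4-c]furan is all-S, i.e. both aryl groups endo (all-cis). Atoms: C1(guaiacyl)–O2–C3–C3a–C4(benzofuranyl)–O5–C6–C6a; ring 1 = C1/O2/C3/C3a/C6a, ring 2 = C3a/C4/O5/C6/C6a.
2. Retrosynthesis: C6–H (as C6–OMe), C1–C6a and C1–O2 are cut together, giving cis-dihydrofuranylmethanol 19 and vanillin-derived acetal 20. The enol ether C6=C6a goes back to a lactol and C3a–C4 is cut as an aldol, giving aldehyde 8 and imide 11. The benzofuran C2–C3 bond is cut as a carbenoid C–H insertion, then the aryl–C(N2) and ArO–CH2 bonds.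
3. Enabling feature: C6a is β to O5, so C6=C6a can be an enol ether nucleophilic at C6a. C1 lies between O2 and an electron-rich arene at the aldehyde oxidation level, so it can be an oxocarbenium carbon. A C6 methoxy group is the temporary helper.
4. Forward order: benzyl ether, aryl diazoacetate, dihydrobenzofuran, anti-aldol, lactol, 2,3-dihydrofuran (ring 2), (4+1) annulation closing ring 1 last, then acetal reduction, ester reduction and desilylation.
5. Stereochemistry: benzofuran C2/C3 from the cis-selective Rh2(R-PTTL)4 insertion; C4/C3a from the oxazolidinone-controlled anti-aldol; C6a and C1 from the key step (cis fusion through the tether, endo aryl under kinetic control).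

Key step: step 12

Assumption: the SMILES is taken as written (cis benzofuran, diaxial furofuran); the hands of Rh2(R-PTTL)4 and of the (S)-oxazolidinone are those expected from the accepted models, and the mirror-image reagent would be used if a model compound showed the opposite sense.
Abbreviations: TIPS = triisopropylsilyl; BF = (2S,3R)-3-(ethoxycarbonyl)-7-methoxy-2-[3-methoxy-4-(triisopropylsilyloxy)phenyl]-2,3-dihydrobenzofuran-5-yl.

Step 1
Reactants: 1 vanillin
Product: 2 3-methoxy-4-(triisopropylsilyloxy)benzaldehyde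
Conditions: TIPSCl, imidazole, DMF, rt
Reagents that add atoms: chlorotriisopropylsilane, CC(C)[Si](Cl)(C(C)C)C(C)C
Why: Phenol silylation; the TIPS aryl ether should survive base, hydride and Lewis acid and leave with fluoride at the end.

Step 2
Reactants: 2 3-methoxy-4-(triisopropylsilyloxy)benzaldehyde
Product: 3 [3-methoxy-4-(triisopropylsilyloxy)phenyl]methanol
Conditions: NaBH4, MeOH, 0 °C
Reagents that add atoms: none
Why: Borohydride reduction of an aryl aldehyde to the benzylic alcohol.

Step 3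
Reactants: 3 [3-methoxy-4-(triisopropylsilyloxy)phenyl]methanol; 4 5-iodovanillin (4-hydroxy-3-iodo-5-methoxybenzaldehyde)
Product: 5 3-iodo-5-methoxy-4-{[3-methoxy-4-(triisopropylsilyloxy)benzyl]oxy}benzaldehyde
Conditions: PPh3, DIAD, THF, 0 °C to rt
Reagents that add atoms: none
Why: Mitsunobu etherification of an acidic phenol (para-formyl, ortho-iodo) with a primary benzylic alcohol under neutral conditions that spare the aryl silyl ether.

Step 4
Reactants: 5 3-iodo-5-methoxy-4-{[3-methoxy-4-(triisopropylsilyloxy)benzyl]oxy}benzaldehyde; 6 ethyl diazoacetate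
Product: 7 ethyl 2-diazo-2-(5-formyl-3-methoxy-2-{[3-methoxy-4-(triisopropylsilyloxy)benzyl]oxy}phenyl)acetate
Conditions: Pd(PPh3)4 (5 mol%), Ag2CO3 (0.5 equiv), Et3N, toluene, rt
Reagents that add atoms: none
Why: Palladium-catalysed cross-coupling of an aryl iodide with the C–H bond of an acceptor diazo ester with retention of the diazo group; the para-formyl group speeds oxidative addition to zerovalent palladium.

Step 5
Reactants: 7 ethyl 2-diazo-2-(5-formyl-3-methoxy-2-{[3-methoxy-4-(triisopropylsilyloxy)benzyl]oxy}phenyl)acetate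
Product: 8 ethyl (2S,3R)-5-formyl-7-methoxy-2-[3-methoxy-4-(triisopropylsilyloxy)phenyl]-2,3-dihydrobenzofuran-3-carboxylate (aryl and ester cis)
Conditions: Rh2(R-PTTL)4 (1 mol%), toluene, −60 °C, slow addition of 7
Reagents that add atoms: none
Why: Dirhodium-carbenoid 1,5 C–H insertion into the oxygen-activated benzylic CH2 (intramolecular C–H functionalisation) closes the furan ring of the benzofuran; the concerted, hydride-transfer-like transition state in the chiral carboxylate pocket should place aryl and ester cis and set C2 (S) and C3 (R).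

Step 6
Reactants: 9 (S)-4-benzyl-1,3-oxazolidin-2-one; 10 pent-4-enoyl chloride
Product: 11 (S)-4-benzyl-3-(pent-4-enoyl)-1,3-oxazolidin-2-one
Conditions: n-BuLi, THF, −78 °C; then 10, −78 to 0 °C
Reagents that add atoms: none
Why: N-acylation of the lithiated oxazolidinone; the allyl group is the masked two-carbon arm C6a–C6.

Step 7
Reactants: 8 ethyl (2S,3R)-5-formyl-7-methoxy-2-[3-methoxy-4-(triisopropylsilyloxy)phenyl]-2,3-dihydrobenzofuran-3-carboxylate; 11 (S)-4-benzyl-3-(pent-4-enoyl)-1,3-oxazolidin-2-one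
Product: 13 (S)-4-benzyl-3-[(2R)-2-{(S)-hydroxy(BF)methyl}pent-4-enoyl]-1,3-oxazolidin-2-one (anti), via silyl ether 12 (not isolated)
Conditions: MgCl2 (20 mol%), Et3N, TMSCl, EtOAc, rt; then citric acid, MeOH, 0 °C
Reagents that add atoms: none
Why: MgCl2-catalysed direct anti-aldol reaction of an N-acyloxazolidinone (soft enolisation, silyl trapping of the aldolate): the chelated Z-enolate is attacked on the face away from the benzyl group through a boat-like transition state, which should set the future C3a (R in 13) and C4 (S) anti, while the benzofuran ester cannot chelate magnesium and is not enolised.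

Step 8
Reactants: 13 (S)-4-benzyl-3-[(2R)-2-{(S)-hydroxy(BF)methyl}pent-4-enoyl]-1,3-oxazolidin-2-one
Product: 16 (S)-4-benzyl-3-{[(2S,3R)-2-BF-5-hydroxytetrahydrofuran-3-yl]carbonyl}-1,3-oxazolidin-2-one (lactol anomers), via diol 14 (not isolated), via hydroxy aldehyde 15 (not isolated)
Conditions: OsO4 (2 mol%), NaIO4, 2,6-lutidine, dioxane/H2O, rt
Reagents that add atoms: sodium periodate, [Na+].[O-]I(=O)(=O)=O (terminal oxidant; the oxygen reaches the alkene through OsO4, O=[Os](=O)(=O)=O)
Why: Lemieux–Johnson oxidative cleavage of the terminal alkene; the γ-hydroxy aldehyde closes at once to the five-membered lactol (ring 2) because the benzylic hydroxyl is the only one present.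

Step 9
Reactants: 16 (S)-4-benzyl-3-{[(2S,3R)-2-BF-5-hydroxytetrahydrofuran-3-yl]carbonyl}-1,3-oxazolidin-2-one
Product: 18 (S)-4-benzyl-3-{[(2S,3R)-2-BF-2,3-dihydrofuran-3-yl]carbonyl}-1,3-oxazolidin-2-one (cis), via lactol mesylate 17 (not isolated)
Conditions: MsCl, Et3N, CH2Cl2, −20 °C to reflux
Reagents that add atoms: none
Why: Lactol dehydration through the anomeric sulfonate (elimination to a cyclic enol ether, as in glycal formation); no Lewis acid is present, and the imide α-C–H is held in the carbonyl plane by allylic strain, so this centre should keep its configuration.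

Step 10
Reactants: 18 (S)-4-benzyl-3-{[(2S,3R)-2-BF-2,3-dihydrofuran-3-yl]carbonyl}-1,3-oxazolidin-2-one
Product: 19 ethyl (2S,3R)-5-[(2S,3S)-3-(hydroxymethyl)-2,3-dihydrofuran-2-yl]-7-methoxy-2-[3-methoxy-4-(triisopropylsilyloxy)phenyl]-2,3-dihydrobenzofuran-3-carboxylate
Conditions: NaBH4, THF/H2O, 0 °C to rt
Reagents that add atoms: none
Why: Reductive removal of the oxazolidinone auxiliary with borohydride in wet THF, selective for the activated imide over the hindered ethyl ester and harmless to the enol ether; it frees the single hydroxyl needed for the key step.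

Step 11
Reactants: 2 3-methoxy-4-(triisopropylsilyloxy)benzaldehyde
Product: 20 4-(dimethoxymethyl)-2-methoxy-1-(triisopropylsilyloxy)benzene
Conditions: HC(OMe)3, TsOH (1 mol%), MeOH, rt; Et3N quench
Reagents that add atoms: trimethyl orthoformate, COC(OC)OC
Why: Acid-catalysed acetalisation driven by the orthoformate; the acetal is the latent oxocarbenium carbon C1 with its guaiacyl group.

Step 12
Reactants: 19 ethyl (2S,3R)-5-[(2S,3S)-3-(hydroxymethyl)-2,3-dihydrofuran-2-yl]-7-methoxy-2-[3-methoxy-4-(triisopropylsilyloxy)phenyl]-2,3-dihydrobenzofuran-3-carboxylate; 20 4-(dimethoxymethyl)-2-methoxy-1-(triisopropylsilyloxy)benzene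
Product: 22 ethyl (2S,3R)-7-methoxy-5-{(1S,3aS,4S,6S,6aR)-6-methoxy-1-[3-methoxy-4-(triisopropylsilyloxy)phenyl]tetrahydro-1H,3H-furo[3,4-c]furan-4-yl}-2-[3-methoxy-4-(triisopropylsilyloxy)phenyl]-2,3-dihydrobenzofuran-3-carboxylate, via mixed acetal 21 (not isolated)
Conditions: TMSOTf (0.2 equiv), 4 Å molecular sieves, CH2Cl2, −78 to −20 °C; Et3N quench
Reagents that add atoms: none
Why: TMSOTf ionises acetal 20 to the aryl-stabilised methoxycarbenium ion, which the only free hydroxyl of 19 captures to give mixed acetal 21; a second ionisation gives the O-alkyl oxocarbenium ion, whose carbon is attacked by the β-carbon of the cyclic enol ether (future C6a), and methanol then adds to the new oxocarbenium ion at C6 from the convex face. The closest known reaction type is Lewis-acid acetal exchange followed by intramolecular oxocarbenium–enol ether (Prins-type) cyclisation of cis-2-aryl-3-(hydroxymethyl)-2,3-dihydrofurans with aryl aldehyde acetals, a formal (4+1) annulation that is known to give diaxial 2,6-diaryl furofurans. Ring 1 (C1, O2, C3, C3a, C6a) closes in a 5-endo-trig mode at the C=O(+) bond and exo with respect to the enol ether C=C, which the cationic acceptor and the strong nucleophile should make feasible. C6a is set by the tether, which reaches only the face of the enol ether carrying the CH2O arm, so the two rings are cis-fused; C1 is set under kinetic control by the E-oxocarbenium ion reacting through the compact transition state with the C=O(+) unit over the C3a–C6a bond and the aryl group over ring 2, which should give the endo aryl group; the C6 acetal centre is not retained. The step needs chemoselectivity for one hydroxyl, secured because the second hydroxymethyl group is still an ethyl ester and both phenols are silyl ethers, and kinetic control at C1 and C4, secured by substoichiometric acid, low temperature and the amine quench before the benzylic C–O bonds can ionise towards the exo isomers.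

Step 13
Reactants: 22 the 6-methoxy furofuran acetal from step 12
Product: 23 ethyl (2S,3R)-7-methoxy-5-{(1S,3aS,4S,6aS)-1-[3-methoxy-4-(triisopropylsilyloxy)phenyl]tetrahydro-1H,3H-furo[3,4-c]furan-4-yl}-2-[3-methoxy-4-(triisopropylsilyloxy)phenyl]-2,3-dihydrobenzofuran-3-carboxylate
Conditions: Et3SiH, BF3·OEt2, CH2Cl2, −78 °C
Reagents that add atoms: none
Why: Ionic hydrogenation of the acetal (BF3 ionises the C6–OMe bond, the silane reduces the bicyclic oxocarbenium ion); no stereocentre is formed, and the low temperature should keep the two endo benzylic C–O bonds intact.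

Step 14
Reactants: 23 the bis-silyl furofuran ethyl ester from step 13
Product: 24 {(2S,3S)-7-methoxy-5-{(1S,3aS,4S,6aS)-1-[3-methoxy-4-(triisopropylsilyloxy)phenyl]tetrahydro-1H,3H-furo[3,4-c]furan-4-yl}-2-[3-methoxy-4-(triisopropylsilyloxy)phenyl]-2,3-dihydrobenzofuran-3-yl}methanol
Conditions: LiAlH4, THF, 0 °C
Reagents that add atoms: none
Why: Hydride reduction of the ester to the primary alcohol, which should be much faster than enolisation, so the cis C3 centre is kept; the ether rings are inert.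

Step 15
Reactants: 24 the bis-silyl furofuran alcohol from step 14
Product: 25 target, (1S,3aS,4S,6aS)-1-(4-hydroxy-3-methoxyphenyl)-4-[(2S,3S)-2-(4-hydroxy-3-methoxyphenyl)-3-(hydroxymethyl)-7-methoxy-2,3-dihydrobenzofuran-5-yl]tetrahydro-1H,3H-furo[3,4-c]furan
Conditions: TBAF, AcOH, THF, 0 °C
Reagents that add atoms: none
Why: Fluoride cleavage of both aryl silyl ethers; the acetic acid buffer keeps the phenoxides from opening the endo benzylic ethers through quinone methides.

**Compound list**
1 | vanillin | COc1cc(C=O)ccc1O | starting material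
2 | 3-methoxy-4-(triisopropylsilyloxy)benzaldehyde | COc1cc(C=O)ccc1O[Si](C(C)C)(C(C)C)C(C)C | intermediate
3 | [3-methoxy-4-(triisopropylsilyloxy)phenyl]methanol | COc1cc(CO)ccc1O[Si](C(C)C)(C(C)C)C(C)C | intermediate
4 | 5-iodovanillin | COc1cc(C=O)cc(I)c1O | starting material
5 | 3-iodo-5-methoxy-4-{[3-methoxy-4-(triisopropylsilyloxy)benzyl]oxy}benzaldehyde | COc1cc(C=O)cc(I)c1OCc1ccc(O[Si](C(C)C)(C(C)C)C(C)C)c(OC)c1 | intermediate
6 | ethyl diazoacetate | CCOC(=O)C=[N+]=[N-] | starting material
7 | ethyl 2-diazo-2-(5-formyl-3-methoxy-2-{[3-methoxy-4-(triisopropylsilyloxy)benzyl]oxy}phenyl)acetate | CCOC(=O)C(=[N+]=[N-])c1cc(C=O)cc(OC)c1OCc1ccc(O[Si](C(C)C)(C(C)C)C(C)C)c(OC)c1 | intermediate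
8 | ethyl (2S,3R)-5-formyl-7-methoxy-2-[3-methoxy-4-(triisopropylsilyloxy)phenyl]-2,3-dihydrobenzofuran-3-carboxylate (cis) | O=Cc1cc(OC)c2c(c1)[C@@H](C(=O)OCC)[C@@H](c1ccc(O[Si](C(C)C)(C(C)C)C(C)C)c(OC)c1)O2 | intermediate
9 | (S)-4-benzyl-1,3-oxazolidin-2-one | O=C1OC[C@H](Cc2ccccc2)N1 | starting material
10 | pent-4-enoyl chloride | C=CCCC(=O)Cl | starting material
11 | (S)-4-benzyl-3-(pent-4-enoyl)-1,3-oxazolidin-2-one | C=CCCC(=O)N1[C@@H](Cc2ccccc2)COC1=O | intermediate
12 | trimethylsilyl ether of aldol adduct 13 | C=CC[C@H]([C@H](O[Si](C)(C)C)c1cc(OC)c2c(c1)[C@@H](C(=O)OCC)[C@@H](c1ccc(O[Si](C(C)C)(C(C)C)C(C)C)c(OC)c1)O2)C(=O)N1[C@@H](Cc2ccccc2)COC1=O | intermediate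
13 | (S)-4-benzyl-3-[(2R)-2-{(S)-hydroxy(BF)methyl}pent-4-enoyl]-1,3-oxazolidin-2-one (anti) | C=CC[C@H]([C@H](O)c1cc(OC)c2c(c1)[C@@H](C(=O)OCC)[C@@H](c1ccc(O[Si](C(C)C)(C(C)C)C(C)C)c(OC)c1)O2)C(=O)N1[C@@H](Cc2ccccc2)COC1=O | intermediate
14 | 4,5-diol from dihydroxylation of 13 (epimers at the new carbinol carbon) | OCC(O)C[C@H]([C@H](O)c1cc(OC)c2c(c1)[C@@H](C(=O)OCC)[C@@H](c1ccc(O[Si](C(C)C)(C(C)C)C(C)C)c(OC)c1)O2)C(=O)N1[C@@H](Cc2ccccc2)COC1=O | intermediate
15 | (S)-4-benzyl-3-[(2R)-2-{(S)-hydroxy(BF)methyl}-4-oxobutanoyl]-1,3-oxazolidin-2-one | O=CC[C@H]([C@H](O)c1cc(OC)c2c(c1)[C@@H](C(=O)OCC)[C@@H](c1ccc(O[Si](C(C)C)(C(C)C)C(C)C)c(OC)c1)O2)C(=O)N1[C@@H](Cc2ccccc2)COC1=O | intermediate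
16 | (S)-4-benzyl-3-{[(2S,3R)-2-BF-5-hydroxytetrahydrofuran-3-yl]carbonyl}-1,3-oxazolidin-2-one (anomers) | OC1C[C@@H](C(=O)N2[C@@H](Cc3ccccc3)COC2=O)[C@@H](c2cc(OC)c3c(c2)[C@@H](C(=O)OCC)[C@@H](c2ccc(O[Si](C(C)C)(C(C)C)C(C)C)c(OC)c2)O3)O1 | intermediate
17 | anomeric methanesulfonate of lactol 16 | CS(=O)(=O)OC1C[C@@H](C(=O)N2[C@@H](Cc3ccccc3)COC2=O)[C@@H](c2cc(OC)c3c(c2)[C@@H](C(=O)OCC)[C@@H](c2ccc(O[Si](C(C)C)(C(C)C)C(C)C)c(OC)c2)O3)O1 | intermediate
18 | (S)-4-benzyl-3-{[(2S,3R)-2-BF-2,3-dihydrofuran-3-yl]carbonyl}-1,3-oxazolidin-2-one (cis) | O=C(N1[C@@H](Cc2ccccc2)COC1=O)[C@@H]1C=CO[C@@H]1c1cc(OC)c2c(c1)[C@@H](C(=O)OCC)[C@@H](c1ccc(O[Si](C(C)C)(C(C)C)C(C)C)c(OC)c1)O2 | intermediate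
19 | ethyl (2S,3R)-5-[(2S,3S)-3-(hydroxymethyl)-2,3-dihydrofuran-2-yl]-7-methoxy-2-[3-methoxy-4-(triisopropylsilyloxy)phenyl]-2,3-dihydrobenzofuran-3-carboxylate | OC[C@@H]1C=CO[C@@H]1c1cc(OC)c2c(c1)[C@@H](C(=O)OCC)[C@@H](c1ccc(O[Si](C(C)C)(C(C)C)C(C)C)c(OC)c1)O2 | intermediate
20 | 4-(dimethoxymethyl)-2-methoxy-1-(triisopropylsilyloxy)benzene | COC(OC)c1ccc(O[Si](C(C)C)(C(C)C)C(C)C)c(OC)c1 | intermediate
21 | mixed methyl acetal of alcohol 19 with the aldehyde of 20 (epimers at the acetal carbon) | COC(OC[C@@H]1C=CO[C@@H]1c1cc(OC)c2c(c1)[C@@H](C(=O)OCC)[C@@H](c1ccc(O[Si](C(C)C)(C(C)C)C(C)C)c(OC)c1)O2)c1ccc(O[Si](C(C)C)(C(C)C)C(C)C)c(OC)c1 | intermediate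
22 | (1S,3aS,4S,6S,6aR)-6-methoxy furofuran acetal, both aryl groups endo, OMe exo | COc1cc([C@H]2OC[C@@H]3[C@H]2[C@@H](OC)O[C@@H]3c2cc(OC)c3c(c2)[C@@H](C(=O)OCC)[C@@H](c2ccc(O[Si](C(C)C)(C(C)C)C(C)C)c(OC)c2)O3)ccc1O[Si](C(C)C)(C(C)C)C(C)C | intermediate
23 | bis-silyl (1S,3aS,4S,6aS)-furofuran ethyl ester | COc1cc([C@H]2OC[C@@H]3[C@H]2CO[C@@H]3c2cc(OC)c3c(c2)[C@@H](C(=O)OCC)[C@@H](c2ccc(O[Si](C(C)C)(C(C)C)C(C)C)c(OC)c2)O3)ccc1O[Si](C(C)C)(C(C)C)C(C)C | intermediate
24 | bis-silyl (1S,3aS,4S,6aS)-furofuran with (2S,3S)-3-hydroxymethyl benzofuran | COc1cc([C@H]2OC[C@@H]3[C@H]2CO[C@@H]3c2cc(OC)c3c(c2)[C@@H](CO)[C@@H](c2ccc(O[Si](C(C)C)(C(C)C)C(C)C)c(OC)c2)O3)ccc1O[Si](C(C)C)(C(C)C)C(C)C | intermediate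
25 | target CNP0303197.1 | COc1cc([C@H]2OC[C@@H]3[C@H]2CO[C@@H]3c2cc(OC)c3c(c2)[C@@H](CO)[C@@H](c2ccc(O)c(OC)c2)O3)ccc1O | target

Total step count: 15. Longest linear sequence: 13 steps (1, 2, 3, 4, 5, 7, 8, 9, 10, 12, 13, 14, 15).

**Steps most likely to fail**

Step 12. The acid may destroy the enol ether or ionise the electron-rich benzylic C–O bonds before the cyclisation is complete, and reversible ring opening may erode the endo selectivity at C1.

Step 4. With the iodide flanked by the benzyloxy group, the aryl–palladium intermediate may decompose the diazo ester (carbene formation and migratory insertion) faster than it couples, and the aldehyde may condense with the diazo ester. The fallback builds the arylacetate first and introduces the diazo group afterwards; it sets out from 5 and returns at 7. The aldehyde of 5 would be masked as the dimethyl acetal F1 (HC(OMe)3, TsOH). The iodide would be coupled with ethyl acetoacetate under CuI, L-proline and Cs2CO3 in DMSO to give the α-aryl acetoacetate F2. A Regitz deacylating diazo transfer (4-acetamidobenzenesulfonyl azide, DBU, MeCN) would give the diazo acetal F3, and PPTS in wet acetone would free the aldehyde to give 7.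

Step 5. The methoxy group next to the benzyloxy substituent may change the fit in the catalyst pocket and lower the enantio- or cis-selectivity, and the aldehyde oxygen may intercept the carbenoid. The fallback gives up catalyst control of the absolute configuration; it sets out from 7 and returns at 8. The insertion would be run with an achiral cis-selective dirhodium carboxylate such as Rh2(O2CCPh3)4 (or the racemic form of the same catalyst). The racemic cis ester would be resolved by preparative chromatography on a chiral stationary phase, and the unwanted enantiomer ent-8 F4 set aside.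

**Further compounds**
F1 | step 4 | 1-(dimethoxymethyl)-3-iodo-5-methoxy-4-{[3-methoxy-4-(triisopropylsilyloxy)benzyl]oxy}benzene | COC(OC)c1cc(I)c(OCc2ccc(O[Si](C(C)C)(C(C)C)C(C)C)c(OC)c2)c(OC)c1
F2 | step 4 | ethyl 2-(5-(dimethoxymethyl)-3-methoxy-2-{[3-methoxy-4-(triisopropylsilyloxy)benzyl]oxy}phenyl)-3-oxobutanoate | CCOC(=O)C(C(C)=O)c1cc(C(OC)OC)cc(OC)c1OCc1ccc(O[Si](C(C)C)(C(C)C)C(C)C)c(OC)c1
F3 | step 4 | ethyl 2-diazo-2-(5-(dimethoxymethyl)-3-methoxy-2-{[3-methoxy-4-(triisopropylsilyloxy)benzyl]oxy}phenyl)acetate | CCOC(=O)C(=[N+]=[N-])c1cc(C(OC)OC)cc(OC)c1OCc1ccc(O[Si](C(C)C)(C(C)C)C(C)C)c(OC)c1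
F4 | step 5 | ent-8, ethyl (2R,3S)-5-formyl-7-methoxy-2-[3-methoxy-4-(triisopropylsilyloxy)phenyl]-2,3-dihydrobenzofuran-3-carboxylate | O=Cc1cc(OC)c2c(c1)[C@H](C(=O)OCC)[C@H](c1ccc(O[Si](C(C)C)(C(C)C)C(C)C)c(OC)c1)O2
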